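**Retrosynthetic overview**

1. Numbering (rearranged drimane): ring A = C1–C2–C3–C4–C5–C10, ring B = C5–C6–C7–C8–C9–C10; C4 carries the exocyclic CH2, C5, C8 and C9 carry methyls, C9 also the arylmethyl group. Endgame: target 31 ⇐ 30 (MOM removal) ⇐ 28 (ortho-lithiation/ClCO2Me) ⇐ 26 (Wittig methylenation at C4, desulfonylation at C1).
2. Key disconnection: ring-A bonds C1–C2 and C5–C10 are made together by an intramolecular Diels–Alder reaction of the acyclic triene 24 (2-silyloxydiene C2=C3–C4(OTBS)=C5 plus (E)-vinyl sulfone C1=C10). Rings A and B form in the same operation; nothing is cyclic before it except the arene.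
3. Enabling feature: the C4 exocyclic methylene of ring A is a latent C4 ketone, that is, the C3=C4 silyl enol ether of a [4+2] adduct. Diene terminus C5 and dienophile carbon C10 are joined by C6–C7–C8–C9 of ring B, so the C5–C10 ring-fusion bond closes ring B while ring A forms. A temporary PhSO2 group on C1 activates the dienophile.
4. Triene precursor 23 ⇐ vinyl sulfone 22 (CH2=CHMgBr on the Weinreb amide) ⇐ aldehyde 21 (Horner–Wadsworth–Emmons) ⇐ iodide 17 + acrylamide 19 (Giese) ⇐ acid 15.
5. C8/C9 stereodiad ⇐ Ireland–Claisen rearrangement of propanoate 12 with chirality transfer from the (R)-lactate-derived allylic alcohol 11 ⇐ aryllithium 9 + allylic bromide 8.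

Key step: step 17

Remark: C5 of 20–23 (the carbon α to the amide or ketone carbonyl) is formed as a mixture of epimers, which is without consequence because it becomes sp2 in 24.

**Route**

Step 1
Reactants: 1 pyrogallol
Product: 2 1,2,3-tris(methoxymethoxy)benzene
Conditions: NaH, MOMCl, DMF, 0 °C → rt
Reagents that add atoms: chloromethyl methyl ether, COCCl
Why: Williamson-type O-alkylation (MOM protection) of all three phenols gives ethers that later direct both ortho-lithiations and leave under mild acid.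

Step 2
Reactants: 3 methyl (R)-lactate
Product: 4 methyl (2R)-2-[(tert-butyldimethylsilyl)oxy]propanoate
Conditions: TBSCl, imidazole, DMF, rt
Reagents that add atoms: tert-butyldimethylsilyl chloride, CC(C)(C)[Si](C)(C)Cl
Why: Standard silyl ether protection of the secondary alcohol leaves the chiral-pool (R)-centre untouched.

Step 3
Reactants: 4 methyl (2R)-2-[(tert-butyldimethylsilyl)oxy]propanoate
Product: 6 ethyl (2E,4R)-4-[(tert-butyldimethylsilyl)oxy]-2-methylpent-2-enoate, via silyloxy aldehyde 5 (not isolated)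
Conditions: i-Bu2AlH (1.05 equiv), CH2Cl2, −78 °C; then Ph3P=C(CH3)CO2Et, −78 °C → rt
Reagents that add atoms: ethyl 2-(triphenylphosphoranylidene)propanoate, CCOC(=O)C(C)=P(c1ccccc1)(c1ccccc1)c1ccccc1
Why: Half-reduction of the ester followed in the same flask by Wittig olefination with the stabilised α-methyl ylide should give the (E)-trisubstituted enoate without epimerising the α-silyloxy aldehyde.

Step 4
Reactants: 6 ethyl (2E,4R)-4-[(tert-butyldimethylsilyl)oxy]-2-methylpent-2-enoate
Product: 7 (2E,4R)-4-[(tert-butyldimethylsilyl)oxy]-2-methylpent-2-en-1-ol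
Conditions: i-Bu2AlH (2.2 equiv), CH2Cl2, −78 °C
Reagents that add atoms: none
Why: 1,2-Reduction of the enoate by the aluminium hydride gives the allylic alcohol with the alkene geometry unchanged.

Step 5
Reactants: 7 (2E,4R)-4-[(tert-butyldimethylsilyl)oxy]-2-methylpent-2-en-1-ol
Product: 8 {[(2R,3E)-5-bromo-4-methylpent-3-en-2-yl]oxy}(tert-butyl)dimethylsilane
Conditions: CBr4, PPh3, CH2Cl2, 0 °C
Reagents that add atoms: carbon tetrabromide, BrC(Br)(Br)Br
Why: Appel bromination of the primary allylic alcohol proceeds by SN2 displacement without allylic transposition under neutral conditions that the silyl ether tolerates.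

Step 6
Reactants: 2 1,2,3-tris(methoxymethoxy)benzene; 8 {[(2R,3E)-5-bromo-4-methylpent-3-en-2-yl]oxy}(tert-butyl)dimethylsilane
Product: 10 tert-butyldimethyl({(2R,3E)-4-methyl-5-[2,3,4-tris(methoxymethoxy)phenyl]pent-3-en-2-yl}oxy)silane, via aryllithium 9 (not isolated)
Conditions: n-BuLi, THF, 0 °C; then CuBr·SMe2 (10 mol %), 8, −78 → 0 °C
Reagents that add atoms: none
Why: MOM-directed ortho-lithiation of 2 at C4 followed by copper-catalysed SN2 allylation at the primary carbon of 8 (the γ-carbon is shielded by the silyloxy-bearing stereocentre) should form the aryl–CH2 bond with retention of the (E)-alkene.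

Step 7
Reactants: 10 tert-butyldimethyl({(2R,3E)-4-methyl-5-[2,3,4-tris(methoxymethoxy)phenyl]pent-3-en-2-yl}oxy)silane
Product: 11 (2R,3E)-4-methyl-5-[2,3,4-tris(methoxymethoxy)phenyl]pent-3-en-2-ol
Conditions: Bu4NF, THF, 0 °C → rt
Reagents that add atoms: none
Why: Fluoride-induced desilylation releases the (R)-allylic alcohol without touching the MOM ethers.

Step 8
Reactants: 11 (2R,3E)-4-methyl-5-[2,3,4-tris(methoxymethoxy)phenyl]pent-3-en-2-ol
Product: 12 (2R,3E)-4-methyl-5-[2,3,4-tris(methoxymethoxy)phenyl]pent-3-en-2-yl propanoate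
Conditions: EtCOCl, pyridine, DMAP (cat.), CH2Cl2, 0 °C
Reagents that add atoms: propanoyl chloride, CCC(=O)Cl
Why: DMAP-catalysed O-acylation of the secondary allylic alcohol occurs with retention at the carbinol centre.

Step 9
Reactants: 12 (2R,3E)-4-methyl-5-[2,3,4-tris(methoxymethoxy)phenyl]pent-3-en-2-yl propanoate
Product: 15 (2R,3S,4E)-2,3-dimethyl-3-[2,3,4-tris(methoxymethoxy)benzyl]hex-4-enoic acid, via silyl ketene acetal 13 (not isolated), via trimethylsilyl ester 14 (not isolated)
Conditions: LiN(i-Pr)2, THF–DMPU (4:1), −78 °C; Me3SiCl; −78 → 50 °C; then aq. NaOH, then citric acid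
Reagents that add atoms: none
Why: Ireland–Claisen rearrangement in which the Z(O)-enolate formed in THF–DMPU is trapped as ketene acetal 13 (CH3 cis to OSi) and rearranges through a chair transition state with the carbinol CH3 equatorial, so that the (R)-C–O centre is transferred to the quaternary C9 and the enolate geometry sets C8 (C8–CH3 and arylmethyl equatorial, C9–CH3 axial), the new alkene being (E).

Step 10
Reactants: 15 (2R,3S,4E)-2,3-dimethyl-3-[2,3,4-tris(methoxymethoxy)benzyl]hex-4-enoic acid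
Product: 16 (2R,3S,4E)-2,3-dimethyl-3-[2,3,4-tris(methoxymethoxy)benzyl]hex-4-en-1-ol
Conditions: LiAlH4, THF, 0 °C → rt
Reagents that add atoms: none
Why: Hydride reduction of the acid through its carboxylate gives the primary alcohol without epimerisation at C8.

Step 11
Reactants: 16 (2R,3S,4E)-2,3-dimethyl-3-[2,3,4-tris(methoxymethoxy)benzyl]hex-4-en-1-ol
Product: 17 1-{[(2E,4S,5R)-6-iodo-4,5-dimethylhex-2-en-4-yl]methyl}-2,3,4-tris(methoxymethoxy)benzene
Conditions: I2, PPh3, imidazole, CH2Cl2, 0 °C → rt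
Reagents that add atoms: iodine, II
Why: Appel-type iodination of the primary alcohol by SN2 displacement of the oxyphosphonium ion, buffered by imidazole to protect the MOM ethers.

Step 12
Reactants: 18 methacryloyl chloride
Product: 19 N-methoxy-N-methylmethacrylamide
Conditions: MeNH(OMe)·HCl, Et3N, CH2Cl2, 0 °C
Reagents that add atoms: N,O-dimethylhydroxylamine hydrochloride, CNOC.Cl
Why: N-Acylation of the hydroxylamine by the acid chloride gives the Weinreb amide acceptor.

Step 13
Reactants: 17 1-{[(2E,4S,5R)-6-iodo-4,5-dimethylhex-2-en-4-yl]methyl}-2,3,4-tris(methoxymethoxy)benzene; 19 N-methoxy-N-methylmethacrylamide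
Product: 20 (5S,6R,7E)-N-methoxy-N,2,5,6-tetramethyl-6-[2,3,4-tris(methoxymethoxy)benzyl]non-7-enamide (C2 epimers)
Conditions: 19 (5 equiv), (Me3Si)3SiH (slow addition), AIBN (cat.), toluene, 80 °C
Reagents that add atoms: none
Why: Giese reaction in which the primary C7 radical adds to the unsubstituted β-carbon of 19 and is reduced by the silane, while 4-exo or 5-endo closure onto the propenyl group cannot compete and the new α-centre is formed without control, which is irrelevant.

Step 14
Reactants: 20 (5S,6R,7E)-N-methoxy-N,2,5,6-tetramethyl-6-[2,3,4-tris(methoxymethoxy)benzyl]non-7-enamide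
Product: 21 (5S,6R)-N-methoxy-N,2,5,6-tetramethyl-7-oxo-6-[2,3,4-tris(methoxymethoxy)benzyl]heptanamide
Conditions: K2OsO4·2H2O (cat.), NaIO4, 2,6-lutidine, dioxane–H2O, rt
Reagents that add atoms: sodium periodate, [Na+].[O-]I(=O)(=O)=O
Why: Lemieux–Johnson oxidative cleavage of the only alkene gives the non-enolisable neopentyl aldehyde, the electron-rich arene being inert to this oxidant pair.

Step 15
Reactants: 21 (5S,6R)-N-methoxy-N,2,5,6-tetramethyl-7-oxo-6-[2,3,4-tris(methoxymethoxy)benzyl]heptanamide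
Product: 22 (5S,6R,7E)-N-methoxy-N,2,5,6-tetramethyl-8-(phenylsulfonyl)-6-[2,3,4-tris(methoxymethoxy)benzyl]oct-7-enamide
Conditions: (EtO)2P(O)CH2SO2Ph, NaH, THF, 0 °C → rt
Reagents that add atoms: diethyl [(phenylsulfonyl)methyl]phosphonate, CCOP(=O)(CS(=O)(=O)c1ccccc1)OCC
Why: Horner–Wadsworth–Emmons olefination with the sulfonyl-stabilised phosphonate should give the (E)-vinyl sulfone, the aldehyde having no α-hydrogen.

Step 16
Reactants: 22 (5S,6R,7E)-N-methoxy-N,2,5,6-tetramethyl-8-(phenylsulfonyl)-6-[2,3,4-tris(methoxymethoxy)benzyl]oct-7-enamide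
Product: 23 (7S,8R,9E)-4,7,8-trimethyl-10-(phenylsulfonyl)-8-[2,3,4-tris(methoxymethoxy)benzyl]deca-1,9-dien-3-one
Conditions: CH2=CHMgBr, THF, −20 → 0 °C; cold 1 M aq. HCl quench
Reagents that add atoms: vinylmagnesium bromide, C=C[Mg]Br
Why: Weinreb ketone synthesis in which the Grignard reagent adds once through the stable chelate, the vinyl sulfone being spared because its β-carbon C10 is neopentylic, and the acidic quench removes MeONHMe before it can add to the enone.

Step 17
Reactants: 23 (7S,8R,9E)-4,7,8-trimethyl-10-(phenylsulfonyl)-8-[2,3,4-tris(methoxymethoxy)benzyl]deca-1,9-dien-3-one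
Product: 26 (4S,4aS,5R,6S,8aS)-5,6,8a-trimethyl-4-(phenylsulfonyl)-5-[2,3,4-tris(methoxymethoxy)benzyl]octahydronaphthalen-1(2H)-one, via silyl dienol ether 24 (not isolated), via cycloadduct silyl enol ether 25 (not isolated)
Conditions: TBSOTf, Et3N, CH2Cl2, −78 → 0 °C; exchange to toluene (pentane filtration from Et3NH·OTf), BHT (cat.), 120 °C, sealed tube; then Bu4NF, AcOH, THF, 0 °C
Reagents that add atoms: none
Why: Soft enolisation of the vinyl ketone toward C5 (its only α-hydrogen) gives the cross-conjugated 2-silyloxydiene 24, which on heating undergoes a concerted, asynchronous intramolecular [4+2] cycloaddition with the (E)-vinyl sulfone, the nucleophilic terminus C5 bonding to the β-carbon C10 and C2 to C1; the closest known reaction type is the type 1 intramolecular Diels–Alder reaction of 1,7,9-decatrienes carrying a terminally activated (E)-dienophile. Ring A is closed by the cycloaddition itself (six-membered carbocyclic [4+2]) and ring B is closed at the same moment by the C5–C10 bond across the four-carbon tether C6–C9 (fused bicyclo[4.4.0] mode). The quaternary C5 and C10 are set trans by the transition state that holds the sulfonyl group endo and the tether exo to the diene (the quaternary C9 cannot sit under C3/C4–OSi), and the (E)-geometry fixes the later deleted C1 centre. The face is chosen by C8 and C9, because in the chair-like tether only the arrangement of the target keeps C8–CH3 and the C9 arylmethyl group equatorial and only the small C9–CH3 axial. The step needs trans fusion, this facial sense and the (3Z)-dienol ether (tether cis to OSi); the last is expected to predominate modestly on allylic-strain grounds, and the (3E)-isomer, which cannot reach the dienophile, is returned as 23 on desilylation and can be recycled. Regiochemistry is fixed by the tether and is also the electronically matched one.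

Step 18
Reactants: 26 (4S,4aS,5R,6S,8aS)-5,6,8a-trimethyl-4-(phenylsulfonyl)-5-[2,3,4-tris(methoxymethoxy)benzyl]octahydronaphthalen-1(2H)-one
Product: 27 1-{[(1R,2S,4aS,8S,8aS)-1,2,4a-trimethyl-5-methylidene-8-(phenylsulfonyl)decahydronaphthalen-1-yl]methyl}-2,3,4-tris(methoxymethoxy)benzene
Conditions: Ph3PCH3Br, KOt-Bu, toluene, rt → 90 °C
Reagents that add atoms: methyltriphenylphosphonium bromide, C[P+](c1ccccc1)(c1ccccc1)c1ccccc1.[Br-]
Why: Wittig methylenation of the hindered C4 ketone with excess ylide at elevated temperature, the ylide being too weak a base to deprotonate the sulfone and C5 being quaternary, so that no stereocentre is at risk.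

Step 19
Reactants: 27 1-{[(1R,2S,4aS,8S,8aS)-1,2,4a-trimethyl-5-methylidene-8-(phenylsulfonyl)decahydronaphthalen-1-yl]methyl}-2,3,4-tris(methoxymethoxy)benzene
Product: 28 1-{[(1R,2S,4aS,8aS)-1,2,4a-trimethyl-5-methylidenedecahydronaphthalen-1-yl]methyl}-2,3,4-tris(methoxymethoxy)benzene
Conditions: 6% Na(Hg), MeOH–THF, −20 °C → rt
Reagents that add atoms: none
Why: Reductive desulfonylation by electron transfer removes the temporary activating group at C1 and leaves the isolated 1,1-disubstituted alkene and the MOM ethers untouched.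

Step 20
Reactants: 28 1-{[(1R,2S,4aS,8aS)-1,2,4a-trimethyl-5-methylidenedecahydronaphthalen-1-yl]methyl}-2,3,4-tris(methoxymethoxy)benzene
Product: 30 methyl 2,3,4-tris(methoxymethoxy)-5-{[(1R,2S,4aS,8aS)-1,2,4a-trimethyl-5-methylidenedecahydronaphthalen-1-yl]methyl}benzoate, via aryllithium 29 (not isolated)
Conditions: n-BuLi, TMEDA, THF, −20 → 0 °C; then cannulation into ClCO2Me (5 equiv), THF, −78 °C
Reagents that add atoms: methyl chloroformate, COC(=O)Cl
Why: Directed ortho-metalation places lithium at the only ring position ortho to an OMOM group, and inverse addition to excess chloroformate gives the methyl ester without over-addition.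

Step 21
Reactants: 30 methyl 2,3,4-tris(methoxymethoxy)-5-{[(1R,2S,4aS,8aS)-1,2,4a-trimethyl-5-methylidenedecahydronaphthalen-1-yl]methyl}benzoate
Product: 31 methyl 2,3,4-trihydroxy-5-{[(1R,2S,4aS,8aS)-1,2,4a-trimethyl-5-methylidenedecahydronaphthalen-1-yl]methyl}benzoate (CNP0162211.1)
Conditions: HCl (cat., 1.25 M in MeOH), MeOH, 0 °C → rt, argon
Reagents that add atoms: none
Why: Acid-catalysed transacetalisation removes the three aryl MOM ethers under conditions that should be too mild to isomerise the exocyclic alkene.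

**Compound list**

1 | pyrogallol (benzene-1,2,3-triol) | Oc1cccc(O)c1O | starting material
2 | 1,2,3-tris(methoxymethoxy)benzene | COCOc1cccc(OCOC)c1OCOC | intermediate
3 | methyl (R)-lactate | C[C@@H](O)C(=O)OC | starting material
4 | methyl (2R)-2-[(tert-butyldimethylsilyl)oxy]propanoate | C[C@@H](O[Si](C)(C)C(C)(C)C)C(=O)OC | intermediate
5 | (2R)-2-[(tert-butyldimethylsilyl)oxy]propanal | C[C@@H](O[Si](C)(C)C(C)(C)C)C=O | intermediate
6 | ethyl (2E,4R)-4-[(tert-butyldimethylsilyl)oxy]-2-methylpent-2-enoate | C[C@@H](O[Si](C)(C)C(C)(C)C)/C=C(\C)C(=O)OCC | intermediate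
7 | (2E,4R)-4-[(tert-butyldimethylsilyl)oxy]-2-methylpent-2-en-1-ol | C[C@@H](O[Si](C)(C)C(C)(C)C)/C=C(\C)CO | intermediate
8 | {[(2R,3E)-5-bromo-4-methylpent-3-en-2-yl]oxy}(tert-butyl)dimethylsilane | C[C@@H](O[Si](C)(C)C(C)(C)C)/C=C(\C)CBr | intermediate
9 | 2,3,4-tris(methoxymethoxy)phenyllithium | [Li]c1ccc(OCOC)c(OCOC)c1OCOC | intermediate
10 | tert-butyldimethyl({(2R,3E)-4-methyl-5-[2,3,4-tris(methoxymethoxy)phenyl]pent-3-en-2-yl}oxy)silane | C[C@@H](O[Si](C)(C)C(C)(C)C)/C=C(\C)Cc1ccc(OCOC)c(OCOC)c1OCOC | intermediate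
11 | (2R,3E)-4-methyl-5-[2,3,4-tris(methoxymethoxy)phenyl]pent-3-en-2-ol | C[C@@H](O)/C=C(\C)Cc1ccc(OCOC)c(OCOC)c1OCOC | intermediate
12 | (2R,3E)-4-methyl-5-[2,3,4-tris(methoxymethoxy)phenyl]pent-3-en-2-yl propanoate | C[C@@H](OC(=O)CC)/C=C(\C)Cc1ccc(OCOC)c(OCOC)c1OCOC | intermediate
13 | trimethyl{[(1Z)-1-({(2R,3E)-4-methyl-5-[2,3,4-tris(methoxymethoxy)phenyl]pent-3-en-2-yl}oxy)prop-1-en-1-yl]oxy}silane (CH3 cis to OSi) | C[C@@H](O/C(O[Si](C)(C)C)=C/C)/C=C(\C)Cc1ccc(OCOC)c(OCOC)c1OCOC | intermediate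
14 | trimethylsilyl (2R,3S,4E)-2,3-dimethyl-3-[2,3,4-tris(methoxymethoxy)benzyl]hex-4-enoate | C/C=C/[C@](C)(Cc1ccc(OCOC)c(OCOC)c1OCOC)[C@@H](C)C(=O)O[Si](C)(C)C | intermediate
15 | (2R,3S,4E)-2,3-dimethyl-3-[2,3,4-tris(methoxymethoxy)benzyl]hex-4-enoic acid | C/C=C/[C@](C)(Cc1ccc(OCOC)c(OCOC)c1OCOC)[C@@H](C)C(=O)O | intermediate
16 | (2R,3S,4E)-2,3-dimethyl-3-[2,3,4-tris(methoxymethoxy)benzyl]hex-4-en-1-ol | C/C=C/[C@](C)(Cc1ccc(OCOC)c(OCOC)c1OCOC)[C@@H](C)CO | intermediate
17 | 1-{[(2E,4S,5R)-6-iodo-4,5-dimethylhex-2-en-4-yl]methyl}-2,3,4-tris(methoxymethoxy)benzene | C/C=C/[C@](C)(Cc1ccc(OCOC)c(OCOC)c1OCOC)[C@@H](C)CI | intermediate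
18 | methacryloyl chloride | C=C(C)C(=O)Cl | starting material
19 | N-methoxy-N-methylmethacrylamide | C=C(C)C(=O)N(C)OC | intermediate
20 | (5S,6R,7E)-N-methoxy-N,2,5,6-tetramethyl-6-[2,3,4-tris(methoxymethoxy)benzyl]non-7-enamide (C2 epimers) | C/C=C/[C@](C)(Cc1ccc(OCOC)c(OCOC)c1OCOC)[C@@H](C)CCC(C)C(=O)N(C)OC | intermediate
21 | (5S,6R)-N-methoxy-N,2,5,6-tetramethyl-7-oxo-6-[2,3,4-tris(methoxymethoxy)benzyl]heptanamide (C2 epimers) | O=C[C@](C)(Cc1ccc(OCOC)c(OCOC)c1OCOC)[C@@H](C)CCC(C)C(=O)N(C)OC | intermediate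
22 | (5S,6R,7E)-N-methoxy-N,2,5,6-tetramethyl-8-(phenylsulfonyl)-6-[2,3,4-tris(methoxymethoxy)benzyl]oct-7-enamide (C2 epimers) | O=S(=O)(c1ccccc1)/C=C/[C@](C)(Cc1ccc(OCOC)c(OCOC)c1OCOC)[C@@H](C)CCC(C)C(=O)N(C)OC | intermediate
23 | (7S,8R,9E)-4,7,8-trimethyl-10-(phenylsulfonyl)-8-[2,3,4-tris(methoxymethoxy)benzyl]deca-1,9-dien-3-one (C4 epimers) | O=S(=O)(c1ccccc1)/C=C/[C@](C)(Cc1ccc(OCOC)c(OCOC)c1OCOC)[C@@H](C)CCC(C)C(=O)C=C | intermediate
24 | tert-butyl({(3Z,7S,8R,9E)-4,7,8-trimethyl-10-(phenylsulfonyl)-8-[2,3,4-tris(methoxymethoxy)benzyl]deca-1,3,9-trien-3-yl}oxy)dimethylsilane | O=S(=O)(c1ccccc1)/C=C/[C@](C)(Cc1ccc(OCOC)c(OCOC)c1OCOC)[C@@H](C)CC/C(C)=C(\O[Si](C)(C)C(C)(C)C)C=C | intermediate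
25 | tert-butyldimethyl({(4S,4aS,5R,6S,8aS)-5,6,8a-trimethyl-4-(phenylsulfonyl)-5-[2,3,4-tris(methoxymethoxy)benzyl]-3,4,4a,5,6,7,8,8a-octahydronaphthalen-1-yl}oxy)silane | CC(C)(C)[Si](C)(C)OC1=CC[C@H](S(=O)(=O)c3ccccc3)[C@H]2[C@](C)(Cc3ccc(OCOC)c(OCOC)c3OCOC)[C@@H](C)CC[C@]12C | intermediate
26 | (4S,4aS,5R,6S,8aS)-5,6,8a-trimethyl-4-(phenylsulfonyl)-5-[2,3,4-tris(methoxymethoxy)benzyl]octahydronaphthalen-1(2H)-one | O=C1CC[C@H](S(=O)(=O)c3ccccc3)[C@H]2[C@](C)(Cc3ccc(OCOC)c(OCOC)c3OCOC)[C@@H](C)CC[C@]12C | intermediate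
27 | 1-{[(1R,2S,4aS,8S,8aS)-1,2,4a-trimethyl-5-methylidene-8-(phenylsulfonyl)decahydronaphthalen-1-yl]methyl}-2,3,4-tris(methoxymethoxy)benzene | C=C1CC[C@H](S(=O)(=O)c3ccccc3)[C@H]2[C@](C)(Cc3ccc(OCOC)c(OCOC)c3OCOC)[C@@H](C)CC[C@]12C | intermediate
28 | 1-{[(1R,2S,4aS,8aS)-1,2,4a-trimethyl-5-methylidenedecahydronaphthalen-1-yl]methyl}-2,3,4-tris(methoxymethoxy)benzene | C=C1CCC[C@H]2[C@](C)(Cc3ccc(OCOC)c(OCOC)c3OCOC)[C@@H](C)CC[C@]12C | intermediate
29 | aryllithium of 28, lithiated ortho to the OMOM group remote from the alkyl chain | C=C1CCC[C@H]2[C@](C)(Cc3cc([Li])c(OCOC)c(OCOC)c3OCOC)[C@@H](C)CC[C@]12C | intermediate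
30 | methyl 2,3,4-tris(methoxymethoxy)-5-{[(1R,2S,4aS,8aS)-1,2,4a-trimethyl-5-methylidenedecahydronaphthalen-1-yl]methyl}benzoate | C=C1CCC[C@H]2[C@](C)(Cc3cc(C(=O)OC)c(OCOC)c(OCOC)c3OCOC)[C@@H](C)CC[C@]12C | intermediate
31 | methyl 2,3,4-trihydroxy-5-{[(1R,2S,4aS,8aS)-1,2,4a-trimethyl-5-methylidenedecahydronaphthalen-1-yl]methyl}benzoate | C=C1CCC[C@H]2[C@](C)(Cc3cc(C(=O)OC)c(O)c(O)c3O)[C@@H](C)CC[C@]12C | target

**Step count and risks**

Total step count: 21. Longest linear sequence: 19 steps (from methyl (R)-lactate 3: steps 2–11 and 13–21).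

Steps most likely to fail:

Step 17. The reactive (3Z)-dienol ether may form incompletely, a 1,5-hydrogen shift in the diene may compete at 120 °C, and trans ring fusion or facial selectivity may erode in the cycloaddition. Fallback, setting out from 23 and returning at 26: an anionic intramolecular double Michael reaction with LiN(SiMe3)2 in THF at −78 → 0 °C. Deprotonation at C5 gives the lithium dienolate F1, whose C5 adds to C10 of the vinyl sulfone to give the ring-B α-sulfonyl carbanion F2. This carbanion closes ring A by 6-endo Michael addition to the acryloyl group and gives the lithium enolate F3, which aqueous NH4Cl protonates to 26. The enolate geometry is irrelevant in this stepwise path, and because the first Michael addition is reversible, the product-determining ring-A closure should select the diequatorial (trans-fused) arrangement.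

Step 9. Enolisation may not be fully Z(O)-selective, the rearrangement may leak through a boat transition state (both give the C8 epimer), and it may be slow at the fully substituted allyl terminus.

Step 16. The Grignard reagent may add in conjugate fashion to the vinyl sulfone, and liberated N,O-dimethylhydroxylamine may add to the vinyl ketone. Fallback, setting out from 22 and returning at 23: reduction of the Weinreb amide with i-Bu2AlH in THF at −78 °C gives the aldehyde F4. Nozaki–Hiyama–Kishi vinylation (CH2=CHBr, CrCl2, NiCl2 (cat.), DMF, rt), which is selective for aldehydes and does not touch vinyl sulfones, gives the allylic alcohol F5. Oxidation with Dess–Martin periodinane in CH2Cl2 gives 23.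

Further compounds
F1 | step 17 | lithium cross-conjugated dienolate of 23 | O=S(=O)(c1ccccc1)/C=C/[C@](C)(Cc1ccc(OCOC)c(OCOC)c1OCOC)[C@@H](C)CCC(C)=C(O[Li])C=C
F2 | step 17 | ring-B-closed α-lithio sulfone (1-acryloyl-1,3,4-trimethyl-3-arylmethyl-2-[lithio(phenylsulfonyl)methyl]cyclohexane, configuration as in 26) | [Li]C(S(=O)(=O)c3ccccc3)[C@H]2[C@](C)(Cc3ccc(OCOC)c(OCOC)c3OCOC)[C@@H](C)CC[C@@]2(C(=O)C=C)C
F3 | step 17 | lithium enolate of 26 | [Li]OC1=CC[C@H](S(=O)(=O)c3ccccc3)[C@H]2[C@](C)(Cc3ccc(OCOC)c(OCOC)c3OCOC)[C@@H](C)CC[C@]12C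
F4 | step 16 | (5S,6R,7E)-2,5,6-trimethyl-8-(phenylsulfonyl)-6-[2,3,4-tris(methoxymethoxy)benzyl]oct-7-enal | O=S(=O)(c1ccccc1)/C=C/[C@](C)(Cc1ccc(OCOC)c(OCOC)c1OCOC)[C@@H](C)CCC(C)C=O
F5 | step 16 | (7S,8R,9E)-4,7,8-trimethyl-10-(phenylsulfonyl)-8-[2,3,4-tris(methoxymethoxy)benzyl]deca-1,9-dien-3-ol | O=S(=O)(c1ccccc1)/C=C/[C@](C)(Cc1ccc(OCOC)c(OCOC)c1OCOC)[C@@H](C)CCC(C)C(O)C=C
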